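## Analysis of the target

The target is a dimeric flavan-3-ol. A 2,3-trans unit (rings A, C and B; 2R,3S) and a 2,3-cis unit (rings D, F and E; 2R,3R) are joined by a diaryl ether between O4' of ring B and C7 of ring D. The four stereocentres form two vicinal pairs separated by two aromatic rings and an ether oxygen, so neither pair can steer the other and each must be set by a reagent. Ten hydroxyls (eight phenolic, two secondary) make the free compound air-sensitive, most of all the pyrogallol ring E. The two benzylic C2–O1 bonds are open to acid ionisation, to hydrogenolysis and, once a para-hydroxyl is free, to base-induced epimerisation through quinone methides. The hard points are the diaryl ether (its oxygen on ring B is flanked by two oxygenated carbons), the distinction of O7 from O5 and O1 on ring D, and the opposite relative configurations of the two units. The strategy rests on C4 of the trans unit: a methylene bound to C4a, a ring A carbon ortho to O1, ortho to the C5 oxygen and para to the C7 oxygen. Ring A is a symmetric phloroglucinol ring, so both carbons ortho to O1 are equivalent, and the C4–C4a bond can be made by attack of that carbon on a terminal epoxide that already carries C2 and C3 in their final configuration.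

## Retrosynthetic reasoning

**27 from 26.** The nine O–benzyl bonds are cut last. Benzyl is the only group used on the hydroxyls that remain in the target, so one neutral hydrogenolysis frees the air-sensitive polyphenol at the very end; the C3 hydroxyl of the cis unit is made last and needs no protection.

**26 from 25, 22 and 21.** The C3–O bond of ring F is traced to ketone 25, because a bulky hydride attacking anti to the C2 aryl group is the reliable way to the 2,3-cis alcohol. The ketone is traced to acid 22 and aldehyde 21 by excision of the carbon substituent on C3 (C3–C bond cut, C3–O made). The forward sequence must keep the C2 stereocentre next to the new carbonyl intact.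

**21 from 18 and 20.** Ring F is cut at O1–C2 and C3–C4. This gives salicylaldehyde 18 and enal 20 (from aldehyde 19 by two-carbon homologation). The cut brings in ring E as a simple building block and lets an aminocatalyst set C2 of the cis unit without reference to the distant trans unit.

**18 from 17, 15, 13 and 14.** The diaryl ether is cut on the ring D side, between the ether oxygen and C7. The formyl group that later becomes C4 of the cis unit sits para to this carbon and activates it for substitution by the hindered phenol 13. The two fluorine atoms of 14 ortho to the formyl group stand in for O5 and O1, so the regiochemistry on ring D is fixed by the aldehyde and not by electrophilic substitution.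

**13 from 12 and 11.** Only protecting-group changes: the C3 hydroxyl is capped as a benzyl ether and the allyl group on O4' is removed, which gives one free phenol for the ether formation.

**11 from 10 (key disconnection).** The C4–C4a bond is cut. Precursor 10 is an aryl ether in which ring A is still an untouched, symmetric 3,5-bis(benzyloxy)phenoxy group and C4 is the terminal carbon of an epoxide. Cutting here, and not at O1–C2, means the ring closure takes place at a non-stereogenic CH2 and cannot erode either stereocentre. The forward reaction must close the six-membered ring (6-endo) and not the five-membered one.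

**10 from 8, 6 and 7.** The epoxide C–O bond at the terminal carbon is cut to give diol 8. The C2–O1 bond is cut to give epoxy alcohol 6 and phenol 7. The forward opening must occur at the benzylic carbon with inversion, so that the trans epoxide gives the relative configuration of a 2,3-trans flavan. It is run with the phenoxide under basic conditions, so that no Lewis acid ionises the oxygenated benzylic carbon or diverts the phloroglucinol nucleophile to C-alkylation.

**6 from 5, 4, 3, 2 and 1.** The epoxide is traced to (E)-allylic alcohol 5, where a tartrate-controlled epoxidation sets both stereocentres of the trans unit in one step. Alcohol 5 comes from aldehyde 3 by olefination and reduction. Aldehyde 3 comes from 1 through 2 by two etherifications, with the hydroxyl para to the formyl group marked by an allyl group. Starting from the aldehyde oxidation level saves a reduction and an oxidation.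

## Alternatives that were turned down

**Alternative 1:** The C2–C3 bond of the trans unit is disconnected as a trans epoxide. In the forward key step, the sulfonium ylide made from the ring B benzylic bromide A1 (which already carries the protected cis flavan) and a chiral sulfide adds to the ring A arylacetaldehyde A2 and closes to the trans epoxide A3. Desilylation and attack of the ring A phenol at the benzylic epoxide carbon would then close ring C.
- For it: the step joins two large halves and makes the C2–C3 bond and both stereocentres at once. On convergence it is stronger than the chosen route, which is linear.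
- Against it: A2 is a 2,4,6-trioxygenated phenylacetaldehyde, easily enolised and prone to self-condensation under the basic ylide conditions. A1 is the most expensive intermediate and would be spent in a step whose selectivity with an electron-rich benzyl ylide and an enolisable aldehyde is uncertain. The later ring closure needs clean inversion at an oxygenated benzylic carbon; any carbocation character gives cis and trans mixtures, and 5-exo attack competes.
- Comparison: the chosen strategy sets the same two stereocentres by a tartrate-controlled epoxidation of a simple allylic alcohol and a base-mediated SN2 opening, and its ring closure touches no stereocentre.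

**Alternative 2:** Ring C is disconnected at O1–C2 and C3–C4 as a [4+2] cycloaddition. The ortho-quinone methide released from the hydroxymethyl phenol A4 by a chiral phosphoric acid adds to the (E)-borylstyrene A5 (again carrying the cis flavan) to give the 2,3-trans 3-boryl chroman A6. Oxidation of the C–B bond with retention would give the 3-hydroxyl.
- For it: two bonds, the ring and both stereocentres in one step. In bond economy it is the strongest of all four strategies.
- Against it: the quinone methide from A4 has no substituent on its methide carbon and should oligomerise readily. Acid-controlled enantioselective additions of this kind are established for aryl-stabilised quinone methides and for more nucleophilic alkenes, not for an alkenyl boronate as hindered as A5. The acid may also protodeboronate A5 or A6. The least precedented step would be run on the most advanced material.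
- Comparison: the chosen route uses only established reaction types and places its one uncertain step early, on material that is a few steps from commercial compounds.

**Alternative 3:** Ring F of the cis unit is disconnected at O1–C2 and C3–C4. Salicylaldehyde A7 and enal A8 react under a diarylprolinol silyl ether (oxa-Michael addition, then aldol condensation) to give the chromene carbaldehyde A9.
- For it: a known organocatalytic reaction that sets C2 of the cis unit and brings in ring E convergently. On the cis ring it is as strong as anything available.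
- Against it: as a strategy it leaves open how the trans unit (two stereocentres, ring C) and the diaryl ether inside A7 are made. Its product carries a formyl group where the hydroxyl belongs, so three more steps follow, and its C2 stereocentre is labile (retro-oxa-Michael, later alpha to a ketone).
- Comparison: this reaction is used in the chosen route as a supporting step (A7, A8 and A9 are identical with 18, 20 and 21). What the chosen strategy adds is a defined solution for the trans unit, with the strategic risk in an early ring closure and not in the last bond-forming events.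

Key step: step 8

Remark on the chemistry: the sense of induction in step 15 is assigned from the usual shielding model of the iminium ion of a diarylprolinol silyl ether; should the opposite sense be found, the (R)-configured catalyst is used instead.

## Route

Step 1
Reactants: 1 3,4,5-trihydroxybenzaldehyde
Product: 2 4-(allyloxy)-3,5-dihydroxybenzaldehyde
Conditions: allyl bromide (1.0 equiv), NaHCO3, DMF, 30 °C
Reagents that add atoms: allyl bromide, C=CCBr
Why: Williamson etherification; the 4-hydroxyl is para to the formyl group and the most acidic, so hydrogencarbonate should ionise it alone and one allyl group should enter there.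

Step 2
Reactants: 2 4-(allyloxy)-3,5-dihydroxybenzaldehyde
Product: 3 4-(allyloxy)-3,5-bis(benzyloxy)benzaldehyde
Conditions: BnBr, K2CO3, DMF, 50 °C
Reagents that add atoms: benzyl bromide, BrCc1ccccc1
Why: Williamson etherification of the two remaining phenols; the aldehyde and the allyl ether are inert to carbonate.

Step 3
Reactants: 3 4-(allyloxy)-3,5-bis(benzyloxy)benzaldehyde
Product: 4 ethyl (E)-3-[4-(allyloxy)-3,5-bis(benzyloxy)phenyl]prop-2-enoate
Conditions: (EtO)2P(O)CH2CO2Et, NaH, THF, 0 °C → rt
Reagents that add atoms: triethyl phosphonoacetate, CCOC(=O)CP(=O)(OCC)OCC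
Why: Horner–Wadsworth–Emmons olefination; the stabilised phosphonate anion should give the E enoate.

Step 4
Reactants: 4 ethyl (E)-enoate
Product: 5 (E)-3-[4-(allyloxy)-3,5-bis(benzyloxy)phenyl]prop-2-en-1-ol
Conditions: i-Bu2AlH (2.5 equiv), CH2Cl2, −78 → 0 °C; aq. potassium sodium tartrate
Reagents that add atoms: none
Why: 1,2-reduction of the unsaturated ester to the allylic alcohol; the alkene geometry and the ethers are untouched.

Step 5
Reactants: 5 (E)-allylic alcohol
Product: 6 [(2S,3S)-3-[4-(allyloxy)-3,5-bis(benzyloxy)phenyl]oxiran-2-yl]methanol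
Conditions: Ti(OiPr)4 (10 mol%), L-(+)-diethyl tartrate (12 mol%), t-BuOOH, 4 Å molecular sieves, CH2Cl2, −20 °C; basic work-up
Reagents that add atoms: tert-butyl hydroperoxide, CC(C)(C)OO
Why: Sharpless asymmetric epoxidation; the L-(+)-tartrate complex delivers oxygen to one face of the (E)-allylic alcohol and should give the (2S,3S) epoxide, which fixes both stereocentres of the trans unit. The isolated allyl ether is not an allylic alcohol and should not react.

Step 6
Reactants: 6 (2S,3S)-epoxy alcohol; 7 3,5-bis(benzyloxy)phenol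
Product: 8 (2S,3R)-3-[4-(allyloxy)-3,5-bis(benzyloxy)phenyl]-3-[3,5-bis(benzyloxy)phenoxy]propane-1,2-diol
Conditions: 7 (1.5 equiv), Cs2CO3 (0.3 equiv), DMF, 70 °C
Reagents that add atoms: none
Why: SN2 opening of a 3-aryl-2,3-epoxy alcohol by a phenoxide at the benzylic carbon with inversion, which sets the later C2 as R; the other epoxide carbon is deactivated by the adjacent CH2OH. Basic, aprotic conditions are chosen so that no Lewis acid ionises the benzylic carbon and the caesium phenoxide reacts at oxygen and not at carbon.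

Step 7
Reactants: 8 (2S,3R)-diol
Product: 10 (S)-2-[(R)-[4-(allyloxy)-3,5-bis(benzyloxy)phenyl][3,5-bis(benzyloxy)phenoxy]methyl]oxirane, via primary tosylate 9 (not isolated)
Conditions: TsCl (1.05 equiv), Et3N, Bu2SnO (2 mol%), CH2Cl2, 0 °C → rt; then K2CO3, MeOH, 0 °C → rt
Reagents that add atoms: none
Why: Tin-acetal-catalysed sulfonylation should pick the primary hydroxyl, and the secondary alkoxide then displaces the tosylate in an intramolecular Williamson closure. The C–O bond at the secondary carbon is not broken, so its configuration is retained.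

Step 8
Reactants: 10 (S)-oxirane with (R)-aryl(aryloxy)methyl substituent
Product: 11 (2R,3S)-2-[4-(allyloxy)-3,5-bis(benzyloxy)phenyl]-5,7-bis(benzyloxy)chroman-3-ol
Conditions: BF3·OEt2 (1.0 equiv), CH2Cl2 (0.01 M), −78 → −30 °C
Reagents that add atoms: none
Why: BF3 binds the epoxide oxygen, the ring A carbon ortho to the ether oxygen O1 (also ortho to one benzyloxy group and para to the other) attacks the terminal CH2 from the rear, and loss of a proton from the arenium ion restores the aromatic ring and leaves the C3 oxygen as the free hydroxyl. The closest known reaction type is the Lewis-acid- or AuCl3-promoted cyclialkylation of aryl glycidyl ethers to chroman-3-ols, an intramolecular Friedel–Crafts alkylation by an epoxide. Ring C closes in the 6-endo mode (both epoxide carbons end up in the new ring); the 5-exo alternative would need attack at the internal carbon, which is secondary, flanked by the bulky benzylic carbon and deactivated inductively by the neighbouring aryloxy-bearing carbon. No stereocentre is formed: C3 is the epoxide CH whose C–O bond stays intact and C2 is a spectator, so the 2,3-trans relationship fixed in steps 5 and 6 is carried over unchanged. Ring A is symmetric, so its two ortho carbons give the same product, and its para carbon cannot reach the epoxide. Ring B is the poorer nucleophile (one ortho and one para oxygen only) and could only close a strained five-membered ring in the endo mode, so it should not compete. The step needs activation of the epoxide in preference to ionisation of the benzylic C2–O1 ether, which the higher basicity of the epoxide oxygen, the only moderately cation-stabilising 3,4,5-trioxygenated ring B, low temperature and high dilution should secure.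

Step 9
Reactants: 11 (2R,3S)-chroman-3-ol
Product: 12 (2R,3S)-2-[4-(allyloxy)-3,5-bis(benzyloxy)phenyl]-3,5,7-tris(benzyloxy)chromane
Conditions: NaH, BnBr, Bu4NI (cat.), DMF, 0 °C → rt
Reagents that add atoms: benzyl bromide, BrCc1ccccc1
Why: Williamson benzylation of the secondary alcohol, so that the azide, isocyanate and fluoroarene chemistry of later steps meets no free hydroxyl. With all phenols protected the flavan is stable to base.

Step 10
Reactants: 12 allyl ether
Product: 13 2,6-bis(benzyloxy)-4-[(2R,3S)-3,5,7-tris(benzyloxy)chroman-2-yl]phenol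
Conditions: Pd(PPh3)4 (5 mol%), morpholine, THF, rt
Reagents that add atoms: none
Why: Tsuji–Trost deallylation; the palladium catalyst ionises only the allyl aryl ether and morpholine traps the allyl group, while benzyl ethers do not react.

Step 11
Reactants: 13 phenol of the trans unit; 14 2,4,6-trifluorobenzaldehyde
Product: 15 4-{2,6-bis(benzyloxy)-4-[(2R,3S)-3,5,7-tris(benzyloxy)chroman-2-yl]phenoxy}-2,6-difluorobenzaldehyde
Conditions: 14 (1.3 equiv), K2CO3, DMF, 0 °C → rt
Reagents that add atoms: none
Why: Nucleophilic aromatic substitution; the formyl group activates all three fluorines, and the phenoxide with two ortho substituents should prefer the unhindered para carbon. The aryloxy group then deactivates the ring against a second substitution.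

Step 12
Reactants: 15 difluoro aldehyde
Product: 17 2,6-bis(benzyloxy)-4-{2,6-bis(benzyloxy)-4-[(2R,3S)-3,5,7-tris(benzyloxy)chroman-2-yl]phenoxy}benzaldehyde, via monobenzyloxy fluoro aldehyde 16 (not isolated)
Conditions: BnOH (2.5 equiv), NaH (2.4 equiv), DMF, 0 → 40 °C
Reagents that add atoms: benzyl alcohol, OCc1ccccc1
Why: Two successive nucleophilic aromatic substitutions of the fluorines ortho to the formyl group by benzyloxide. Fluoride is displaced far faster than the aryloxide para to the formyl group, so the diaryl ether should survive if excess alkoxide and heat are avoided.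

Step 13
Reactants: 17 2,6-bis(benzyloxy)benzaldehyde
Product: 18 2-(benzyloxy)-4-{2,6-bis(benzyloxy)-4-[(2R,3S)-3,5,7-tris(benzyloxy)chroman-2-yl]phenoxy}-6-hydroxybenzaldehyde
Conditions: MgBr2·OEt2 (3 equiv), toluene–Et2O, 60 °C; aq. NH4Cl
Reagents that add atoms: none
Why: Chelation-controlled debenzylation; magnesium bridges the carbonyl oxygen and one ortho ether oxygen, and bromide removes that benzyl group only. The two ortho ethers are equivalent and the resulting magnesium phenoxide chelate protects the second one, so one salicylaldehyde should result.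

Step 14
Reactants: 19 3,4,5-tris(benzyloxy)benzaldehyde
Product: 20 (E)-3-[3,4,5-tris(benzyloxy)phenyl]prop-2-enal
Conditions: Ph3P=CHCHO (1.1 equiv), toluene, 80 °C
Reagents that add atoms: (triphenylphosphoranylidene)acetaldehyde, O=CC=P(c1ccccc1)(c1ccccc1)c1ccccc1
Why: Wittig olefination with a stabilised ylide, which should give the E enal; a small excess of ylide limits a second homologation.

Step 15
Reactants: 18 salicylaldehyde; 20 (E)-enal
Product: 21 (R)-5-(benzyloxy)-7-{2,6-bis(benzyloxy)-4-[(2R,3S)-3,5,7-tris(benzyloxy)chroman-2-yl]phenoxy}-2-[3,4,5-tris(benzyloxy)phenyl]-2H-chromene-3-carbaldehyde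
Conditions: (S)-2-[diphenyl(trimethylsilyloxy)methyl]pyrrolidine (20 mol%), 2-nitrobenzoic acid (20 mol%), 4 Å molecular sieves, toluene, rt
Reagents that add atoms: none
Why: Organocatalytic domino oxa-Michael addition and aldol condensation; the phenol adds to the beta carbon of the iminium ion of 20, and the resulting enamine condenses with the formyl group to close ring F. The new C2 stereocentre is set by the catalyst, whose silyloxydiphenylmethyl group shields one face of the iminium ion, so the phenol should add to the open face and give the R configuration regardless of the distant trans unit.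

Step 16
Reactants: 21 chromene-3-carbaldehyde
Product: 22 (R)-5-(benzyloxy)-7-{2,6-bis(benzyloxy)-4-[(2R,3S)-3,5,7-tris(benzyloxy)chroman-2-yl]phenoxy}-2-[3,4,5-tris(benzyloxy)phenyl]-2H-chromene-3-carboxylic acid
Conditions: NaClO2, NaH2PO4, 2-methyl-2-butene (excess), t-BuOH–THF–H2O, 0 °C → rt
Reagents that add atoms: sodium chlorite, [Na+].[O-]Cl=O
Why: Pinnick oxidation of the unsaturated aldehyde to the acid without touching the double bond; the alkene scavenger removes hypochlorous acid before it can chlorinate the electron-rich rings.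

Step 17
Reactants: 22 chromene-3-carboxylic acid
Product: 25 (R)-5-(benzyloxy)-7-{2,6-bis(benzyloxy)-4-[(2R,3S)-3,5,7-tris(benzyloxy)chroman-2-yl]phenoxy}-2-[3,4,5-tris(benzyloxy)phenyl]chroman-3-one, via acyl azide 23 (not isolated), via vinyl isocyanate 24 (not isolated)
Conditions: (PhO)2P(O)N3, Et3N, toluene, rt → 80 °C; then 1 M HCl aq, THF, rt
Reagents that add atoms: water, O
Why: Curtius rearrangement of the unsaturated acyl azide moves C3 from carbon to nitrogen with loss of N2, and mild aqueous acid hydrolyses the vinyl isocyanate through the enamine to the C3 ketone. This is the established route from 2H-chromene-3-carboxylic acids to chroman-3-ones; dilute acid at room temperature is chosen to spare the C2 stereocentre next to the new carbonyl.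

Step 18
Reactants: 25 chroman-3-one
Product: 26 (2R,3R)-5-(benzyloxy)-7-{2,6-bis(benzyloxy)-4-[(2R,3S)-3,5,7-tris(benzyloxy)chroman-2-yl]phenoxy}-2-[3,4,5-tris(benzyloxy)phenyl]chroman-3-ol
Conditions: LiBH(s-Bu)3 (1.5 equiv), LiBr, THF, −78 °C; aq. NH4Cl
Reagents that add atoms: none
Why: Diastereoselective ketone reduction; the bulky hydride should approach the carbonyl from the face away from the pseudo-equatorial C2 aryl group and give the axial, 2,3-cis alcohol (3R), as is known for flavan-3-ones. At −78 °C reduction should outrun enolisation.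

Step 19
Reactants: 26 nonabenzyl ether
Product: 27 (2R,3R)-7-{2,6-dihydroxy-4-[(2R,3S)-3,5,7-trihydroxychroman-2-yl]phenoxy}-2-(3,4,5-trihydroxyphenyl)chromane-3,5-diol
Conditions: H2 (1 atm), Pd(OH)2/C, THF–MeOH, rt; filtration under argon
Reagents that add atoms: none
Why: Hydrogenolysis of all nine benzyl ethers under neutral conditions; the diaryl ether is inert and, with short reaction time, the benzylic C2–O1 bonds of the two pyran rings should survive, as in known debenzylations of catechin derivatives.

## Compound list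

1 | 3,4,5-trihydroxybenzaldehyde | O=Cc1cc(O)c(O)c(O)c1 | starting material
2 | 4-(allyloxy)-3,5-dihydroxybenzaldehyde | O=Cc1cc(O)c(OCC=C)c(O)c1 | intermediate
3 | 4-(allyloxy)-3,5-bis(benzyloxy)benzaldehyde | O=Cc1cc(OCc9ccccc9)c(OCC=C)c(OCc9ccccc9)c1 | intermediate
4 | ethyl (E)-3-[4-(allyloxy)-3,5-bis(benzyloxy)phenyl]prop-2-enoate | CCOC(=O)/C=C/c1cc(OCc9ccccc9)c(OCC=C)c(OCc9ccccc9)c1 | intermediate
5 | (E)-3-[4-(allyloxy)-3,5-bis(benzyloxy)phenyl]prop-2-en-1-ol | OC/C=C/c1cc(OCc9ccccc9)c(OCC=C)c(OCc9ccccc9)c1 | intermediate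
6 | [(2S,3S)-3-[4-(allyloxy)-3,5-bis(benzyloxy)phenyl]oxiran-2-yl]methanol | OC[C@@H]1O[C@H]1c1cc(OCc9ccccc9)c(OCC=C)c(OCc9ccccc9)c1 | intermediate
7 | 3,5-bis(benzyloxy)phenol | Oc1cc(OCc9ccccc9)cc(OCc9ccccc9)c1 | starting material
8 | (2S,3R)-3-[4-(allyloxy)-3,5-bis(benzyloxy)phenyl]-3-[3,5-bis(benzyloxy)phenoxy]propane-1,2-diol | c9ccccc9COc1cc(OCc9ccccc9)cc(c1)O[C@H](c1cc(OCc9ccccc9)c(OCC=C)c(OCc9ccccc9)c1)[C@@H](O)CO | intermediate
9 | (2S,3R)-3-[4-(allyloxy)-3,5-bis(benzyloxy)phenyl]-3-[3,5-bis(benzyloxy)phenoxy]-2-hydroxypropyl 4-methylbenzenesulfonate (not isolated) | c9ccccc9COc1cc(OCc9ccccc9)cc(c1)O[C@H](c1cc(OCc9ccccc9)c(OCC=C)c(OCc9ccccc9)c1)[C@@H](O)COS(=O)(=O)c1ccc(C)cc1 | intermediate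
10 | (S)-2-[(R)-[4-(allyloxy)-3,5-bis(benzyloxy)phenyl][3,5-bis(benzyloxy)phenoxy]methyl]oxirane | c9ccccc9COc1cc(OCc9ccccc9)cc(c1)O[C@H](c1cc(OCc9ccccc9)c(OCC=C)c(OCc9ccccc9)c1)[C@@H]5CO5 | intermediate
11 | (2R,3S)-2-[4-(allyloxy)-3,5-bis(benzyloxy)phenyl]-5,7-bis(benzyloxy)chroman-3-ol | c9ccccc9COc1cc(OCc9ccccc9)c2c(c1)O[C@H](c1cc(OCc9ccccc9)c(OCC=C)c(OCc9ccccc9)c1)[C@@H](O)C2 | intermediate
12 | (2R,3S)-2-[4-(allyloxy)-3,5-bis(benzyloxy)phenyl]-3,5,7-tris(benzyloxy)chromane | c9ccccc9COc1cc(OCc9ccccc9)c2c(c1)O[C@H](c1cc(OCc9ccccc9)c(OCC=C)c(OCc9ccccc9)c1)[C@@H](OCc9ccccc9)C2 | intermediate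
13 | 2,6-bis(benzyloxy)-4-[(2R,3S)-3,5,7-tris(benzyloxy)chroman-2-yl]phenol | c9ccccc9COc1cc(OCc9ccccc9)c2c(c1)O[C@H](c1cc(OCc9ccccc9)c(O)c(OCc9ccccc9)c1)[C@@H](OCc9ccccc9)C2 | intermediate
14 | 2,4,6-trifluorobenzaldehyde | O=Cc1c(F)cc(F)cc1F | starting material
15 | 4-{2,6-bis(benzyloxy)-4-[(2R,3S)-3,5,7-tris(benzyloxy)chroman-2-yl]phenoxy}-2,6-difluorobenzaldehyde | c9ccccc9COc1cc(OCc9ccccc9)c2c(c1)O[C@H](c1cc(OCc9ccccc9)c(Oc3cc(F)c(C=O)c(F)c3)c(OCc9ccccc9)c1)[C@@H](OCc9ccccc9)C2 | intermediate
16 | 2-(benzyloxy)-4-{2,6-bis(benzyloxy)-4-[(2R,3S)-3,5,7-tris(benzyloxy)chroman-2-yl]phenoxy}-6-fluorobenzaldehyde (not isolated) | c9ccccc9COc1cc(OCc9ccccc9)c2c(c1)O[C@H](c1cc(OCc9ccccc9)c(Oc3cc(F)c(C=O)c(OCc9ccccc9)c3)c(OCc9ccccc9)c1)[C@@H](OCc9ccccc9)C2 | intermediate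
17 | 2,6-bis(benzyloxy)-4-{2,6-bis(benzyloxy)-4-[(2R,3S)-3,5,7-tris(benzyloxy)chroman-2-yl]phenoxy}benzaldehyde | c9ccccc9COc1cc(OCc9ccccc9)c2c(c1)O[C@H](c1cc(OCc9ccccc9)c(Oc3cc(OCc9ccccc9)c(C=O)c(OCc9ccccc9)c3)c(OCc9ccccc9)c1)[C@@H](OCc9ccccc9)C2 | intermediate
18 | 2-(benzyloxy)-4-{2,6-bis(benzyloxy)-4-[(2R,3S)-3,5,7-tris(benzyloxy)chroman-2-yl]phenoxy}-6-hydroxybenzaldehyde | c9ccccc9COc1cc(OCc9ccccc9)c2c(c1)O[C@H](c1cc(OCc9ccccc9)c(Oc3cc(O)c(C=O)c(OCc9ccccc9)c3)c(OCc9ccccc9)c1)[C@@H](OCc9ccccc9)C2 | intermediate
19 | 3,4,5-tris(benzyloxy)benzaldehyde | O=Cc1cc(OCc9ccccc9)c(OCc9ccccc9)c(OCc9ccccc9)c1 | starting material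
20 | (E)-3-[3,4,5-tris(benzyloxy)phenyl]prop-2-enal | O=C/C=C/c1cc(OCc9ccccc9)c(OCc9ccccc9)c(OCc9ccccc9)c1 | intermediate
21 | (R)-5-(benzyloxy)-7-{2,6-bis(benzyloxy)-4-[(2R,3S)-3,5,7-tris(benzyloxy)chroman-2-yl]phenoxy}-2-[3,4,5-tris(benzyloxy)phenyl]-2H-chromene-3-carbaldehyde | c9ccccc9COc1cc(OCc9ccccc9)c2c(c1)O[C@H](c1cc(OCc9ccccc9)c(Oc3cc(OCc9ccccc9)c4c(c3)O[C@H](c3cc(OCc9ccccc9)c(OCc9ccccc9)c(OCc9ccccc9)c3)C(C=O)=C4)c(OCc9ccccc9)c1)[C@@H](OCc9ccccc9)C2 | intermediate
22 | (R)-5-(benzyloxy)-7-{2,6-bis(benzyloxy)-4-[(2R,3S)-3,5,7-tris(benzyloxy)chroman-2-yl]phenoxy}-2-[3,4,5-tris(benzyloxy)phenyl]-2H-chromene-3-carboxylic acid | c9ccccc9COc1cc(OCc9ccccc9)c2c(c1)O[C@H](c1cc(OCc9ccccc9)c(Oc3cc(OCc9ccccc9)c4c(c3)O[C@H](c3cc(OCc9ccccc9)c(OCc9ccccc9)c(OCc9ccccc9)c3)C(C(=O)O)=C4)c(OCc9ccccc9)c1)[C@@H](OCc9ccccc9)C2 | intermediate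
23 | (R)-5-(benzyloxy)-7-{2,6-bis(benzyloxy)-4-[(2R,3S)-3,5,7-tris(benzyloxy)chroman-2-yl]phenoxy}-2-[3,4,5-tris(benzyloxy)phenyl]-2H-chromene-3-carbonyl azide (not isolated) | c9ccccc9COc1cc(OCc9ccccc9)c2c(c1)O[C@H](c1cc(OCc9ccccc9)c(Oc3cc(OCc9ccccc9)c4c(c3)O[C@H](c3cc(OCc9ccccc9)c(OCc9ccccc9)c(OCc9ccccc9)c3)C(C(=O)N=[N+]=[N-])=C4)c(OCc9ccccc9)c1)[C@@H](OCc9ccccc9)C2 | intermediate
24 | (R)-5-(benzyloxy)-7-{2,6-bis(benzyloxy)-4-[(2R,3S)-3,5,7-tris(benzyloxy)chroman-2-yl]phenoxy}-3-isocyanato-2-[3,4,5-tris(benzyloxy)phenyl]-2H-chromene (not isolated) | c9ccccc9COc1cc(OCc9ccccc9)c2c(c1)O[C@H](c1cc(OCc9ccccc9)c(Oc3cc(OCc9ccccc9)c4c(c3)O[C@H](c3cc(OCc9ccccc9)c(OCc9ccccc9)c(OCc9ccccc9)c3)C(N=C=O)=C4)c(OCc9ccccc9)c1)[C@@H](OCc9ccccc9)C2 | intermediate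
25 | (R)-5-(benzyloxy)-7-{2,6-bis(benzyloxy)-4-[(2R,3S)-3,5,7-tris(benzyloxy)chroman-2-yl]phenoxy}-2-[3,4,5-tris(benzyloxy)phenyl]chroman-3-one | c9ccccc9COc1cc(OCc9ccccc9)c2c(c1)O[C@H](c1cc(OCc9ccccc9)c(Oc3cc(OCc9ccccc9)c4c(c3)O[C@H](c3cc(OCc9ccccc9)c(OCc9ccccc9)c(OCc9ccccc9)c3)C(=O)C4)c(OCc9ccccc9)c1)[C@@H](OCc9ccccc9)C2 | intermediate
26 | (2R,3R)-5-(benzyloxy)-7-{2,6-bis(benzyloxy)-4-[(2R,3S)-3,5,7-tris(benzyloxy)chroman-2-yl]phenoxy}-2-[3,4,5-tris(benzyloxy)phenyl]chroman-3-ol | c9ccccc9COc1cc(OCc9ccccc9)c2c(c1)O[C@H](c1cc(OCc9ccccc9)c(Oc3cc(OCc9ccccc9)c4c(c3)O[C@H](c3cc(OCc9ccccc9)c(OCc9ccccc9)c(OCc9ccccc9)c3)[C@H](O)C4)c(OCc9ccccc9)c1)[C@@H](OCc9ccccc9)C2 | intermediate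
27 | (2R,3R)-7-{2,6-dihydroxy-4-[(2R,3S)-3,5,7-trihydroxychroman-2-yl]phenoxy}-2-(3,4,5-trihydroxyphenyl)chromane-3,5-diol | Oc1cc(O)c2c(c1)O[C@H](c1cc(O)c(Oc3cc(O)c4c(c3)O[C@H](c3cc(O)c(O)c(O)c3)[C@H](O)C4)c(O)c1)[C@@H](O)C2 | target

## Step count and least certain steps

Total: 19 steps. Longest linear sequence: 18 steps (steps 1–13 and 15–19); step 14 is a one-step side branch.

**Step 8 (key step).** The Lewis acid may ionise the benzylic C2–O1 ether instead of the epoxide, or the activated epoxide may be opened at the internal carbon (5-exo closure), by an external nucleophile or by a second molecule. All of these are open to an electrophile that sits next to an oxygenated benzylic carbon and faces a very electron-rich arene. The fallback removes the epoxide and its regiochemical choice. It sets out from diol 8, whose primary hydroxyl is oxidised with TEMPO (cat.) and PhI(OAc)2 to (2R,3R)-3-[4-(allyloxy)-3,5-bis(benzyloxy)phenyl]-3-[3,5-bis(benzyloxy)phenoxy]-2-hydroxypropanal F1. Treatment of this aldehyde with BF3·OEt2 and Et3SiH in CH2Cl2 at −78 °C should close ring C by intramolecular Friedel–Crafts hydroxyalkylation, which can only give the six-membered ring, to the (2R,3S)-2-[4-(allyloxy)-3,5-bis(benzyloxy)phenyl]-5,7-bis(benzyloxy)chromane-3,4-diol F2 (epimers at C4, formed in the flask). Its doubly activated benzylic C4 hydroxyl is then removed by ionic hydrogenation in the same flask, and the route is rejoined at 11.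

**Step 17.** The C2 stereocentre of the cis unit may epimerise during the acidic hydrolysis, by enolisation of the ketone or by tautomerisation of the intermediate enamine toward C2, which is benzylic and bears oxygen; the isocyanate may also be lost to urea formation with the enamine. The fallback reaches the ketone under neutral conditions. It sets out from aldehyde 21, which is decarbonylated with stoichiometric RhCl(PPh3)3 in toluene at 100 °C to (S)-5-(benzyloxy)-7-{2,6-bis(benzyloxy)-4-[(2R,3S)-3,5,7-tris(benzyloxy)chroman-2-yl]phenoxy}-2-[3,4,5-tris(benzyloxy)phenyl]-2H-chromene F6 (same spatial arrangement at C2 as in 21; only the descriptor changes). Hydroboration with BH3·THF anti to the C2 aryl group and oxidation with NaOH and H2O2 give the 2,3-trans alcohol (2R,3S)-5-(benzyloxy)-7-{2,6-bis(benzyloxy)-4-[(2R,3S)-3,5,7-tris(benzyloxy)chroman-2-yl]phenoxy}-2-[3,4,5-tris(benzyloxy)phenyl]chroman-3-ol F7. Dess–Martin periodinane oxidises it to 25, where the route is rejoined.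

**Step 15.** The aldol closure may be slow on the electron-rich formyl group flanked by two ortho oxygens, and the reversible oxa-Michael addition may erode the facial selectivity; since the trans unit is enantiopure, this would show as a mixture of diastereomers. The fallback uses a stronger, irreversible acceptor. It sets out from aldehyde 19, which is condensed with nitromethane (NH4OAc, AcOH, 90 °C) to (E)-1,2,3-tris(benzyloxy)-5-(2-nitroethenyl)benzene F4. Salicylaldehyde 18 and this nitroalkene are combined under a cinchona-derived amine–thiourea catalyst in an oxa-Michael, Henry and dehydration sequence to (R)-5-(benzyloxy)-7-{2,6-bis(benzyloxy)-4-[(2R,3S)-3,5,7-tris(benzyloxy)chroman-2-yl]phenoxy}-3-nitro-2-[3,4,5-tris(benzyloxy)phenyl]-2H-chromene F5. Reductive hydrolysis of the nitroalkene (iron powder, AcOH, aqueous THF, 50 °C) gives ketone 25, where the route is rejoined; steps 16 and 17 are then not needed.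

**Step 11.** The phenoxide may attack a carbon ortho to the formyl group instead of the para carbon, or a second phenoxide may displace another fluorine, because all three fluorines of 14 are activated. The fallback fixes the position by the leaving group. It sets out from phenol 13, which is coupled under Ullmann conditions (CuI, picolinic acid, K3PO4, DMSO, 80 °C) with 2,6-bis(benzyloxy)-4-bromobenzaldehyde F3, itself made from commercial 4-bromo-2,6-difluorobenzaldehyde with BnOH and NaH. The product is 17, where the route is rejoined; step 12 is then not needed.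

## Further compounds

F1 | step 8 | (2R,3R)-3-[4-(allyloxy)-3,5-bis(benzyloxy)phenyl]-3-[3,5-bis(benzyloxy)phenoxy]-2-hydroxypropanal | c9ccccc9COc1cc(OCc9ccccc9)cc(c1)O[C@H](c1cc(OCc9ccccc9)c(OCC=C)c(OCc9ccccc9)c1)[C@@H](O)C=O
F2 | step 8 | (2R,3S)-2-[4-(allyloxy)-3,5-bis(benzyloxy)phenyl]-5,7-bis(benzyloxy)chromane-3,4-diol (mixture at C4) | c9ccccc9COc1cc(OCc9ccccc9)c2c(c1)O[C@H](c1cc(OCc9ccccc9)c(OCC=C)c(OCc9ccccc9)c1)[C@@H](O)C2O
F3 | step 11 | 2,6-bis(benzyloxy)-4-bromobenzaldehyde | O=Cc1c(OCc9ccccc9)cc(Br)cc1OCc9ccccc9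
F4 | step 15 | (E)-1,2,3-tris(benzyloxy)-5-(2-nitroethenyl)benzene | O=[N+]([O-])/C=C/c1cc(OCc9ccccc9)c(OCc9ccccc9)c(OCc9ccccc9)c1
F5 | step 15 | (R)-5-(benzyloxy)-7-{2,6-bis(benzyloxy)-4-[(2R,3S)-3,5,7-tris(benzyloxy)chroman-2-yl]phenoxy}-3-nitro-2-[3,4,5-tris(benzyloxy)phenyl]-2H-chromene | c9ccccc9COc1cc(OCc9ccccc9)c2c(c1)O[C@H](c1cc(OCc9ccccc9)c(Oc3cc(OCc9ccccc9)c4c(c3)O[C@H](c3cc(OCc9ccccc9)c(OCc9ccccc9)c(OCc9ccccc9)c3)C([N+](=O)[O-])=C4)c(OCc9ccccc9)c1)[C@@H](OCc9ccccc9)C2
F6 | step 17 | (S)-5-(benzyloxy)-7-{2,6-bis(benzyloxy)-4-[(2R,3S)-3,5,7-tris(benzyloxy)chroman-2-yl]phenoxy}-2-[3,4,5-tris(benzyloxy)phenyl]-2H-chromene | c9ccccc9COc1cc(OCc9ccccc9)c2c(c1)O[C@H](c1cc(OCc9ccccc9)c(Oc3cc(OCc9ccccc9)c4c(c3)O[C@H](c3cc(OCc9ccccc9)c(OCc9ccccc9)c(OCc9ccccc9)c3)C=C4)c(OCc9ccccc9)c1)[C@@H](OCc9ccccc9)C2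
F7 | step 17 | (2R,3S)-5-(benzyloxy)-7-{2,6-bis(benzyloxy)-4-[(2R,3S)-3,5,7-tris(benzyloxy)chroman-2-yl]phenoxy}-2-[3,4,5-tris(benzyloxy)phenyl]chroman-3-ol | c9ccccc9COc1cc(OCc9ccccc9)c2c(c1)O[C@H](c1cc(OCc9ccccc9)c(Oc3cc(OCc9ccccc9)c4c(c3)O[C@H](c3cc(OCc9ccccc9)c(OCc9ccccc9)c(OCc9ccccc9)c3)[C@@H](O)C4)c(OCc9ccccc9)c1)[C@@H](OCc9ccccc9)C2
A1 | alternative 1 | ring B benzylic bromide carrying the protected cis flavan | BrCc1cc(OCc9ccccc9)c(Oc3cc(OCc9ccccc9)c4c(c3)O[C@H](c3cc(OCc9ccccc9)c(OCc9ccccc9)c(OCc9ccccc9)c3)[C@H](OCc9ccccc9)C4)c(OCc9ccccc9)c1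
A2 | alternative 1 | 2-[2,4-bis(benzyloxy)-6-(tert-butyldimethylsilyloxy)phenyl]acetaldehyde | CC(C)(C)[Si](C)(C)Oc1cc(OCc9ccccc9)cc(OCc9ccccc9)c1CC=O
A3 | alternative 1 | (2S,3S)-trans-epoxide (flavan numbering) linking ring A and ring B of the trans unit | CC(C)(C)[Si](C)(C)Oc1cc(OCc9ccccc9)cc(OCc9ccccc9)c1C[C@@H]5O[C@H]5c1cc(OCc9ccccc9)c(Oc3cc(OCc9ccccc9)c4c(c3)O[C@H](c3cc(OCc9ccccc9)c(OCc9ccccc9)c(OCc9ccccc9)c3)[C@H](OCc9ccccc9)C4)c(OCc9ccccc9)c1
A4 | alternative 2 | 3,5-bis(benzyloxy)-2-(hydroxymethyl)phenol | OCc1c(O)cc(OCc9ccccc9)cc1OCc9ccccc9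
A5 | alternative 2 | (E)-2-arylethenyl pinacol boronate of ring B carrying the protected cis flavan | CC1(C)OB(/C=C/c2cc(OCc9ccccc9)c(Oc3cc(OCc9ccccc9)c4c(c3)O[C@H](c3cc(OCc9ccccc9)c(OCc9ccccc9)c(OCc9ccccc9)c3)[C@H](OCc9ccccc9)C4)c(OCc9ccccc9)c2)OC1(C)C
A6 | alternative 2 | 2,3-trans-2-aryl-3-(pinacolboryl)chroman with the target configuration at C2 and C3 | c9ccccc9COc1cc(OCc9ccccc9)c2c(c1)O[C@H](c1cc(OCc9ccccc9)c(Oc3cc(OCc9ccccc9)c4c(c3)O[C@H](c3cc(OCc9ccccc9)c(OCc9ccccc9)c(OCc9ccccc9)c3)[C@H](OCc9ccccc9)C4)c(OCc9ccccc9)c1)[C@@H](B5OC(C)(C)C(C)(C)O5)C2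
A7 | alternative 3 | 2-(benzyloxy)-4-{2,6-bis(benzyloxy)-4-[(2R,3S)-3,5,7-tris(benzyloxy)chroman-2-yl]phenoxy}-6-hydroxybenzaldehyde | c9ccccc9COc1cc(OCc9ccccc9)c2c(c1)O[C@H](c1cc(OCc9ccccc9)c(Oc3cc(O)c(C=O)c(OCc9ccccc9)c3)c(OCc9ccccc9)c1)[C@@H](OCc9ccccc9)C2
A8 | alternative 3 | (E)-3-[3,4,5-tris(benzyloxy)phenyl]prop-2-enal | O=C/C=C/c1cc(OCc9ccccc9)c(OCc9ccccc9)c(OCc9ccccc9)c1
A9 | alternative 3 | (R)-2-aryl-2H-chromene-3-carbaldehyde attached to the protected trans flavan | c9ccccc9COc1cc(OCc9ccccc9)c2c(c1)O[C@H](c1cc(OCc9ccccc9)c(Oc3cc(OCc9ccccc9)c4c(c3)O[C@H](c3cc(OCc9ccccc9)c(OCc9ccccc9)c(OCc9ccccc9)c3)C(C=O)=C4)c(OCc9ccccc9)c1)[C@@H](OCc9ccccc9)C2
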